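Stir substrate and reagent in a flask of constant volume, and see how much target stands at the end.

    substrate + reagent ⇌ target (K1 = 360 /M, k1 = 32 /M/s, Ea1 = 48.0 kJ/mol, ΔH1 = −57.0 kJ/mol)
    target ⇌ isomer of the product (K2 = 3.7, k2 = 0.73 /s, Ea2 = 89.0 kJ/mol, ΔH2 = 4.00 kJ/mol)
    (constants at 100 °C)

| setting | gamma | zeta | alpha | eta |
|---|---|---|---|---|
| substrate | 10 mM | 10 mM | 10 mM (fed, over 4.0 s) | 10 mM |
| reagent | 0.600 equiv | 0.600 equiv (fed, over 4.0 s) | 0.600 equiv | 0.600 equiv (fed, over 4.0 s) |
| time | 6.0 s | 6.0 s | 6.0 s | 6.0 s |
| remark | everything together at the start at 80 °C, warmed to 100 °C at 4.0 s | the addition at 80 °C, then warmed to 100 °C; the feed brings no volume worth counting | all else is in the flask from the start; the feed brings no volume worth counting | all else is in the flask from the start; the feed brings no volume worth counting |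
| temperature |  |  | 100 °C | 100 °C |

- constants are those at 100 °C; use the activation energies and enthalpies for any other temperature

- which flask leads in amount of target, in percent of the substrate charged ("all alike" within 1.5 percentage points) (gamma / zeta / alpha / eta / all alike)
- how much target is there at the end, in percent of the substrate charged: gamma
- how much target is there at the end, in percent of the substrate charged: zeta
- how much target is there at the end, in percent of the substrate charged: alpha
- how much target is there at the end, in percent of the substrate charged: eta

Count turnovers. Target and isomer of the product relax toward their ratio at the turnover rate λ, the sum of the forward and backward constants of the second step at the hot temperature: λ = 0.927 /s. With the sum of the two held fixed, the excess of target over its equilibrium share of that sum shrinks as exp(−λt). Gamma and zeta get 2.00 s hot, which is longer than 1/λ. That makes 1.85 turnovers, so with the first step stopped, that excess at the warming keeps 15.7% of itself. This reckons the split within the pair, not the gap between flasks, so bracket a flask held hot throughout.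

Bound from above: take the first step's rate at full charges, with nothing consumed, and divide by the forward constant of the second step. This quasi-steady ceiling is 26.3% of the substrate charged. Tighten it: let substrate fall first-order under the full reagent, start the clock at half the feed, and let target be made and lost. That gives 14.6%. Bound from below: solve the equilibrium of both steps, a quadratic in the total converted, which leaves target at 11.3%. Target forms before isomer of the product, so it should come down to that level from above.

The forecast gives 13% for gamma, 12.7% for zeta, 12.1% for alpha and 12.1% for eta, inside the bracket, and answers all alike: “target is quickly drained to isomer, so it sits at a plateau where formation roughly balances loss”.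

The simulation gives 12.9% for gamma, 12.9% for zeta, 12.2% for alpha and 12.2% for eta, so the answer is all alike.

The second step holds target down: alpha without it ends at 32.1% against 12.2%. The equilibrium share of target in the pair is 21.3%. In gamma the share stood at 74.7% at 4.00 s; λ with the first step stopped brings it to 29.6%, and the end reads 38.2%, higher than that. In zeta the same reckoning goes from 82.9% to 30.9%, and the end reads 43.7%, again higher.

(The numbers of this flask are assumed; the run is a simulation.)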